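(The numbers in the tables are calculated on assumed constants.)

In these flasks complex with one exchanged cannot be made free of complex with two exchanged, since in the proposed steps the same incoming ligand serves both exchanges. The question is how much of it forms, and so what share of the two products is complex with one exchanged (the selectivity).

| flask | starting complex | incoming ligand | leaving ligand | protic impurity | remark | time |
|---|---|---|---|---|---|---|
| Sunday's | 0.083 M | 0.0747 M | 0.0415 M | 0.083 M | run made earlier |  |
| Thursday's | 0.083 M | 0.0747 M | 0.021 M | 0.083 M | run made earlier |  |
| Friday's | 0.083 M | 0.0747 M | 0.083 M | 0.083 M | run made earlier |  |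
| Wednesday's | 0.042 M | 0.0747 M | 0.0415 M | 0.083 M | run made earlier |  |
| dusk | 0.083 M | 0.0747 M | 0.0415 M | 0.0830 M | a single well-mixed tank run continuously and read at steady state, 40 h in it on average |  |
| summer | 0.083 M | 0.0747 M (fed, over 32.0 h) | 0.0415 M | 0.0830 M | a stirred flask in which incoming ligand is dosed at a steady rate over 32.0 h without added volume, worked up at 40 h | 40 h |
| winter | 0.083 M | 0.0747 M | 0.0415 M | 0.0830 M | one stirred flow tank at steady state, fed with the mixture as stated, mean residence time 200 h |  |
| midnight | 0.083 M | 0.0747 M | 0.0415 M | 0.0830 M | everything together in a closed stirred flask, run for 40 h | 40 h |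

- Sunday's (time / h: complex with one exchanged / %, complex with two exchanged / %): 1.33: 3.2, 0; 4.00: 8.6, 0; 6.00: 11.6, 0.3; 10.0: 16.4, 0.9; 15.0: 20.7, 1.5; 20.0: 22.2, 1.5; 25.0: 23.5, 2.1
- Thursday's (time / h: complex with one exchanged / %, complex with two exchanged / %): 1.33: 3.2, 0.7; 4.00: 8.3, 0.3; 6.00: 11.8, 1.5; 10.0: 17.3, 0.8; 15.0: 21.6, 1.7; 20.0: 24.5, 1.8; 25.0: 26.1, 3.2
- Friday's (time / h: complex with one exchanged / %, complex with two exchanged / %): 1.33: 2.9, 0.4; 4.00: 8.4, 0; 6.00: 11.5, 0.3; 10.0: 14.3, 1.7; 15.0: 16.9, 0.9; 20.0: 19.3, 2.2; 25.0: 19.5, 1.6
- Wednesday's (time / h: complex with one exchanged / %, complex with two exchanged / %): 5.00: 11.0, 0.8; 10.0: 17.4, 1.0; 15.0: 21.4, 1.9; 20.0: 24.7, 2.2; 25.0: 26.6, 3.8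

(standard deviation of a reading: 0.5 percentage points)

- the stated concentrations are those of everything mixed, before any reaction; amounts are the same in each set-up
- steps that have been proposed: complex with one exchanged + incoming ligand <-> leaving ligand + complex with two exchanged; protic impurity + incoming ligand -> quenched reagent; starting complex + incoming ligand <-> leaving ligand + complex with one exchanged; leaving ligand -> by-product carried off
- the feed brings no volume worth counting
- the earlier runs were made in a closed, stirred flask

* the set-up with the highest share of complex with one exchanged in all that became complex with one exchanged or complex with two exchanged, at the outlet or at the end ("none" if the first two lie within 2 percentage points) (dusk / summer / winter / midnight / none)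
* share of complex with one exchanged in all that became complex with one exchanged or complex with two exchanged, at the outlet or at the end, dusk
* share of complex with one exchanged in all that became complex with one exchanged or complex with two exchanged, at the outlet or at the end, summer
* share of complex with one exchanged in all that became complex with one exchanged or complex with two exchanged, at the outlet or at the end, winter
* share of complex with one exchanged in all that became complex with one exchanged or complex with two exchanged, at the outlet or at the end, midnight

Sunday's run has the charges of midnight, and at 25.0 h it reads 23.5 % of complex with one exchanged and 2.1 % of complex with two exchanged, each with a scatter of 0.5 percentage points, so what follows is rough. Reagent-hours are the charge of incoming ligand multiplied by the time it has stood in the flask, counted as though none were used. The leak, the ratio of complex with two exchanged to complex with one exchanged gained per reagent-hour, reads 0.0479 M⁻¹ h⁻¹ from Sunday's run, and this reckoning takes it as constant.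

Midnight and summer share their charges and their 40 h, but summer's incoming ligand enters over 32.0 h. Midnight's incoming ligand therefore stands for 40 h, and summer's, fed evenly, for 24.0 h on average, so summer collects a factor of 0.600 of midnight's reagent-hours. Summer should end with the higher share because its reagent-hours are fewer. By this reckoning midnight ends at 87.5 % and summer at 92.1 %.

The forecast, which differs slightly from this, names summer as best, with dusk 88.5 %, summer 93 %, winter 85.5 % and midnight 88 %, saying “Dosing keeps reagent low while one-exchanged complex builds”.

The flasks give dusk 82.0 %, summer 90.8 %, winter 65.5 % and midnight 84.3 %, so summer is best. The reckoning stood 3.2 points above midnight and 1.3 points above summer.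

    complex with one exchanged + incoming ligand ⇌ leaving ligand + complex with two exchanged (K = 36.0, k = 0.130 M⁻¹ h⁻¹)
    protic impurity + incoming ligand → quenched reagent (k = 0.0790 M⁻¹ h⁻¹)
    starting complex + incoming ligand ⇌ leaving ligand + complex with one exchanged (K = 0.560, k = 0.350 M⁻¹ h⁻¹)
    leaving ligand → by-product carried off (k = 0.00800 h⁻¹)

Summer has not come to rest at 40.0 h, with 58.5 % of its incoming ligand still there. Left until 400 h, that falls to 3.68 % and leaving ligand goes from 121 % to 13.1 % of its charge. Complex with two exchanged climbs from 2.34 % to 15.5 % of the starting complex charged, and the share drops to 53.9 %. The neighbour flask doses 0.019 M of incoming ligand on summer's schedule, and for its reagent-hours the leak gives 97.9 %. The computed share in the neighbour flask is 97.8 %.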